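**Retrosynthetic overview**
1. Last bond C7–C8: B-alkyl Suzuki coupling of the alkyl boronate 15 (C8–C15, furan, methyl ester) with the vinyl iodide acid 24 (C1–C7, free acid), so the ester and the acid never have to be told apart.
2. C9 stereocentre, isopropenyl group and C8 in one step: enantioselective copper-catalysed SN2' substitution of the prenyl-derived allylic phosphate 13 with diborylmethane 14. This replaces the usual chiral-pool or auxiliary alkylation followed by stepwise olefinations.
3. 13 from the Z-enoate 11 (Still–Gennari olefination of an α-homoprenyl phosphonate with 3-(furan-3-yl)propanal) by SeO2 oxidation of the terminal (E)-methyl group and phosphorylation.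
4. 24 from pent-4-yn-1-ol: Zr-catalysed carboalumination/iodination (6E), Wittig reaction with an α-homoprenyl ylide (2E), saponification.
5. No ring is formed: the furan is bought in as 3-bromofuran and the rest of the target is acyclic.

Assumption: the antipode of the chiral carbene ligand that delivers the CH2B(pin) group to the Re face of C3 of 13 (giving (R)-15, which is 9S in the target) is assigned on a model substrate and then used; locants C1–C15 are those of the pentadecatrienoic acid chain of the target.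

**Route**

Step 1
Reactants: 1 3-bromofuran; 2 oxetane
Product: 4 3-(furan-3-yl)propan-1-ol, via furan-3-yllithium 3 (not isolated)
Conditions: n-BuLi, THF, −78 °C; then 2, BF3·OEt2, −78 °C; then H2O
Reagents that add atoms: none
Why: Bromine–lithium exchange gives the 3-furyllithium, which is stable below −70 °C, and it opens the BF3-activated oxetane (Lewis-acid-promoted oxetane ring opening) to add the three-carbon alcohol chain.

Step 2
Reactants: 4 3-(furan-3-yl)propan-1-ol
Product: 5 3-(furan-3-yl)propanal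
Conditions: Dess–Martin periodinane, CH2Cl2, 0 °C → rt
Reagents that add atoms: none
Why: Dess–Martin oxidation stops at the aldehyde under near-neutral conditions that the furan tolerates.

Step 3
Reactants: 6 methyl 2-[bis(2,2,2-trifluoroethoxy)phosphoryl]acetate; 7 5-bromo-2-methylpent-2-ene
Product: 9 methyl 2-[bis(2,2,2-trifluoroethoxy)phosphoryl]-6-methylhept-5-enoate (racemic), via sodiated phosphonoacetate 8 (not isolated)
Conditions: NaH, DMF, 0 °C; then 7, NaI (10 mol %), 50 °C (6 in 1.5-fold excess)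
Reagents that add atoms: none
Why: SN2 C-alkylation of the soft phosphonoacetate carbanion with the primary homoallylic bromide (phosphonate alkylation); the excess of 6 suppresses dialkylation and NaH avoids transesterification of the trifluoroethyl esters.

Step 4
Reactants: 9 methyl 2-[bis(2,2,2-trifluoroethoxy)phosphoryl]-6-methylhept-5-enoate; 5 3-(furan-3-yl)propanal
Product: 11 methyl (2Z)-5-(furan-3-yl)-2-(4-methylpent-3-en-1-yl)pent-2-enoate, via potassiated phosphonate 10 (not isolated)
Conditions: KN(SiMe3)2, 18-crown-6, THF, −78 °C; then 5, −78 °C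
Reagents that add atoms: none
Why: Still–Gennari olefination: the electron-poor trifluoroethyl phosphonate with a dissociated potassium counter-ion eliminates fast from the kinetic adduct and gives the Z-trisubstituted enoate (ester cis to the furylethyl chain, the 12Z alkene of the target).

Step 5
Reactants: 11 methyl (2Z)-5-(furan-3-yl)-2-(4-methylpent-3-en-1-yl)pent-2-enoate
Product: 12 methyl (2Z)-5-(furan-3-yl)-2-[(3E)-5-hydroxy-4-methylpent-3-en-1-yl]pent-2-enoate
Conditions: SeO2 (0.5 equiv), t-BuOOH (3 equiv), salicylic acid (10 mol %), CH2Cl2, 0 °C → rt, stopped at partial conversion, 11 recycled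
Reagents that add atoms: tert-butyl hydroperoxide, CC(C)(C)OO (oxygen, relayed through selenium dioxide, O=[Se]=O)
Why: SeO2 allylic oxidation (ene reaction, then [2,3]-sigmatropic shift) attacks the most electron-rich trisubstituted alkene at its (E)-methyl group; the enoate alkene is deactivated, and 3-alkylfurans of the dendrolasin type are known to survive these conditions.

Step 6
Reactants: 12 methyl (2Z)-5-(furan-3-yl)-2-[(3E)-5-hydroxy-4-methylpent-3-en-1-yl]pent-2-enoate
Product: 13 methyl (2Z)-2-[(3E)-5-[(diethoxyphosphoryl)oxy]-4-methylpent-3-en-1-yl]-5-(furan-3-yl)pent-2-enoate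
Conditions: ClP(O)(OEt)2, Et3N, DMAP (10 mol %), CH2Cl2, 0 °C
Reagents that add atoms: diethyl chlorophosphate, CCOP(=O)(Cl)OCC
Why: O-phosphorylation of the primary allylic alcohol gives the leaving group needed for copper-catalysed allylic substitution without touching the alkene geometry.

Step 7
Reactants: 13 methyl (2Z)-2-[(3E)-5-[(diethoxyphosphoryl)oxy]-4-methylpent-3-en-1-yl]-5-(furan-3-yl)pent-2-enoate; 14 2,2'-methylenebis(4,4,5,5-tetramethyl-1,3,2-dioxaborolane)
Product: 15 methyl (2Z)-5-(furan-3-yl)-2-[(3R)-4-methyl-3-[(4,4,5,5-tetramethyl-1,3,2-dioxaborolan-2-yl)methyl]pent-4-en-1-yl]pent-2-enoate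
Conditions: CuCl (5 mol %), chiral sulfonate-bearing imidazolinium salt (carbene precursor, 5.5 mol %), NaOMe (1.5 equiv), THF, 22 °C
Reagents that add atoms: none
Why: Proposed new method: copper-catalysed enantioselective SN2' allylic substitution, in which NaOMe turns 14 into an α-boryl alkyl–copper species on the chiral carbene–monovalent copper catalyst, which adds anti to the phosphate at C3 through a trivalent copper σ-allyl intermediate and reductively eliminates there, so that one step creates the stereocentre (Re-face delivery gives R), the 1,1-disubstituted alkene and the CH2B handle; the closest known reactions are carbene–copper-catalysed SN2' substitutions of di- and trisubstituted allylic phosphates with this same diborylmethane and copper-catalysed SN2' alkylations of 2-methyl-substituted allylic chlorides with Grignard reagents, but this combination is untested.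

Step 8
Reactants: 16 pent-4-yn-1-ol
Product: 18 (4E)-5-iodo-4-methylpent-4-en-1-ol, via alkenyldimethylalane 17 (not isolated)
Conditions: AlMe3 (3 equiv), Cp2ZrCl2 (25 mol %), CH2Cl2, 0 °C → rt; then I2, THF, −30 °C; aq. potassium sodium tartrate
Reagents that add atoms: trimethylaluminium, C[Al](C)C; iodine, II
Why: Zirconium-catalysed carboalumination (Negishi) adds methyl and aluminium syn across the terminal alkyne with methyl on the internal carbon, and iodinolysis with retention gives the (E)-vinyl iodide that fixes the 6E geometry.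

Step 9
Reactants: 18 (4E)-5-iodo-4-methylpent-4-en-1-ol
Product: 19 (4E)-5-iodo-4-methylpent-4-enal
Conditions: Dess–Martin periodinane, CH2Cl2, 0 °C → rt
Reagents that add atoms: none
Why: Dess–Martin oxidation gives the aldehyde without touching the vinyl iodide.

Step 10
Reactants: 20 ethyl 2-(triphenyl-λ5-phosphanylidene)acetate; 7 5-bromo-2-methylpent-2-ene
Product: 22 ethyl 6-methyl-2-(triphenyl-λ5-phosphanylidene)hept-5-enoate, via phosphonium bromide 21 (not isolated)
Conditions: 7 (1.5 equiv), NaI (20 mol %), MeCN, reflux; then aq. NaOH, CH2Cl2, rt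
Reagents that add atoms: none
Why: C-alkylation of the stabilised ylide with the primary halide gives the phosphonium salt, and aqueous base regenerates the α-substituted stabilised ylide.

Step 11
Reactants: 19 (4E)-5-iodo-4-methylpent-4-enal; 22 ethyl 6-methyl-2-(triphenyl-λ5-phosphanylidene)hept-5-enoate
Product: 23 ethyl (2E,6E)-7-iodo-6-methyl-2-(4-methylpent-3-en-1-yl)hepta-2,6-dienoate
Conditions: toluene, 90 °C
Reagents that add atoms: none
Why: Wittig reaction of an α-substituted stabilised ylide with an unbranched aldehyde gives the E-trisubstituted enoate (chain trans to the ester, the 2E alkene of the target).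

Step 12
Reactants: 23 ethyl (2E,6E)-7-iodo-6-methyl-2-(4-methylpent-3-en-1-yl)hepta-2,6-dienoate
Product: 24 (2E,6E)-7-iodo-6-methyl-2-(4-methylpent-3-en-1-yl)hepta-2,6-dienoic acid
Conditions: LiOH, THF/MeOH/H2O, 45 °C; then aq. HCl to pH 3
Reagents that add atoms: lithium hydroxide, [Li+].[OH-] (hydroxide oxygen)
Why: Saponification is done while this ester is the only one in the molecule, and the vinyl iodide and alkenes are inert to hydroxide.

Step 13
Reactants: 15 methyl (2Z)-5-(furan-3-yl)-2-[(3R)-4-methyl-3-[(4,4,5,5-tetramethyl-1,3,2-dioxaborolan-2-yl)methyl]pent-4-en-1-yl]pent-2-enoate; 24 (2E,6E)-7-iodo-6-methyl-2-(4-methylpent-3-en-1-yl)hepta-2,6-dienoic acid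
Product: 25 (2E,6E,9S,12Z)-15-(furan-3-yl)-12-(methoxycarbonyl)-6-methyl-2-(4-methylpent-3-en-1-yl)-9-(prop-1-en-2-yl)pentadeca-2,6,12-trienoic acid
Conditions: Pd(OAc)2 (10 mol %), RuPhos (20 mol %), K3PO4 (4 equiv), 1,4-dioxane/H2O, 80 °C; then aq. NaH2PO4
Reagents that add atoms: none
Why: B-alkyl Suzuki–Miyaura coupling: zerovalent palladium inserts into the vinyl iodide with retention of the 6E geometry, the primary alkyl boronate transmetalates with base, and the bulky phosphine favours reductive elimination over β-hydride elimination; C9 is not involved, so its configuration is kept (the label changes from R to S only through CIP priorities), and the acid travels as its potassium carboxylate.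

**Compound list**
1 | 3-bromofuran | Brc1ccoc1 | starting material
2 | oxetane | C1COC1 | starting material
3 | furan-3-yllithium | [Li]c1ccoc1 | intermediate
4 | 3-(furan-3-yl)propan-1-ol | OCCCc1ccoc1 | intermediate
5 | 3-(furan-3-yl)propanal | O=CCCc1ccoc1 | intermediate
6 | methyl 2-[bis(2,2,2-trifluoroethoxy)phosphoryl]acetate | COC(=O)CP(=O)(OCC(F)(F)F)OCC(F)(F)F | starting material
7 | 5-bromo-2-methylpent-2-ene | CC(C)=CCCBr | starting material
8 | sodium 1-[bis(2,2,2-trifluoroethoxy)phosphoryl]-2-methoxy-2-oxoethan-1-ide | [Na+].COC(=O)[CH-]P(=O)(OCC(F)(F)F)OCC(F)(F)F | intermediate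
9 | methyl 2-[bis(2,2,2-trifluoroethoxy)phosphoryl]-6-methylhept-5-enoate (racemic) | COC(=O)C(CCC=C(C)C)P(=O)(OCC(F)(F)F)OCC(F)(F)F | intermediate
10 | potassium 2-[bis(2,2,2-trifluoroethoxy)phosphoryl]-1-methoxy-6-methyl-1-oxohept-5-en-2-ide | [K+].COC(=O)[C-](CCC=C(C)C)P(=O)(OCC(F)(F)F)OCC(F)(F)F | intermediate
11 | methyl (2Z)-5-(furan-3-yl)-2-(4-methylpent-3-en-1-yl)pent-2-enoate | CC(C)=CCC/C(=C/CCc1ccoc1)C(=O)OC | intermediate
12 | methyl (2Z)-5-(furan-3-yl)-2-[(3E)-5-hydroxy-4-methylpent-3-en-1-yl]pent-2-enoate | OC/C(C)=C/CC/C(=C/CCc1ccoc1)C(=O)OC | intermediate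
13 | methyl (2Z)-2-[(3E)-5-[(diethoxyphosphoryl)oxy]-4-methylpent-3-en-1-yl]-5-(furan-3-yl)pent-2-enoate | CCOP(=O)(OCC)OC/C(C)=C/CC/C(=C/CCc1ccoc1)C(=O)OC | intermediate
14 | 2,2'-methylenebis(4,4,5,5-tetramethyl-1,3,2-dioxaborolane) | CC1(C)OB(CB2OC(C)(C)C(C)(C)O2)OC1(C)C | starting material
15 | methyl (2Z)-5-(furan-3-yl)-2-[(3R)-4-methyl-3-[(4,4,5,5-tetramethyl-1,3,2-dioxaborolan-2-yl)methyl]pent-4-en-1-yl]pent-2-enoate | C=C(C)[C@H](CB1OC(C)(C)C(C)(C)O1)CC/C(=C/CCc1ccoc1)C(=O)OC | intermediate
16 | pent-4-yn-1-ol | C#CCCCO | starting material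
17 | [(1E)-5-[(dimethylalumanyl)oxy]-2-methylpent-1-en-1-yl]dimethylalumane | C[Al](C)OCCC/C(C)=C/[Al](C)C | intermediate
18 | (4E)-5-iodo-4-methylpent-4-en-1-ol | OCCC/C(C)=C/I | intermediate
19 | (4E)-5-iodo-4-methylpent-4-enal | O=CCC/C(C)=C/I | intermediate
20 | ethyl 2-(triphenyl-λ5-phosphanylidene)acetate | CCOC(=O)C=P(c1ccccc1)(c1ccccc1)c1ccccc1 | starting material
21 | (1-ethoxy-6-methyl-1-oxohept-5-en-2-yl)triphenylphosphonium bromide (racemic) | [Br-].CCOC(=O)C(CCC=C(C)C)[P+](c1ccccc1)(c1ccccc1)c1ccccc1 | intermediate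
22 | ethyl 6-methyl-2-(triphenyl-λ5-phosphanylidene)hept-5-enoate | CCOC(=O)C(CCC=C(C)C)=P(c1ccccc1)(c1ccccc1)c1ccccc1 | intermediate
23 | ethyl (2E,6E)-7-iodo-6-methyl-2-(4-methylpent-3-en-1-yl)hepta-2,6-dienoate | CCOC(=O)/C(CCC=C(C)C)=C/CC/C(C)=C/I | intermediate
24 | (2E,6E)-7-iodo-6-methyl-2-(4-methylpent-3-en-1-yl)hepta-2,6-dienoic acid | OC(=O)/C(CCC=C(C)C)=C/CC/C(C)=C/I | intermediate
25 | (2E,6E,9S,12Z)-15-(furan-3-yl)-12-(methoxycarbonyl)-6-methyl-2-(4-methylpent-3-en-1-yl)-9-(prop-1-en-2-yl)pentadeca-2,6,12-trienoic acid | C=C(C)[C@H](C/C=C(\C)CC/C=C(\CCC=C(C)C)C(=O)O)CC/C(=C/CCc1ccoc1)C(=O)OC | target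

**Step count**
Total: 13 steps. Longest linear sequence: 7 steps (steps 1, 2, 4, 5, 6, 7, 13, from 3-bromofuran).

**Three steps most likely to fail, with fallbacks**

Step 7 (enantioselective SN2' with diborylmethane on a 2-methyl-substituted phosphate; regioselectivity and ee are unproven). The fallback sets out from 12 and comes back at 15, and makes the stereocentre as a C–B bond first. Alcohol 12 is acylated with methyl chloroformate and pyridine to methyl (2Z)-5-(furan-3-yl)-2-[(3E)-5-[(methoxycarbonyl)oxy]-4-methylpent-3-en-1-yl]pent-2-enoate F1. Copper-catalysed enantioselective γ-borylation (CuCl, NaO-t-Bu, chiral bisphosphine, B2pin2, THF) then gives the allylic boronate methyl (2Z)-5-(furan-3-yl)-2-[(3R)-4-methyl-3-(4,4,5,5-tetramethyl-1,3,2-dioxaborolan-2-yl)pent-4-en-1-yl]pent-2-enoate F2. Matteson homologation (BrCH2Cl, n-BuLi, THF, −78 °C → rt) inserts CH2 into the C–B bond with retention and delivers 15.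

Step 13 (primary alkyl pinacol boronates transmetalate slowly, and the partner carries a free acid). The fallback sets out from 15 and comes back at 25, and replaces boron by zinc. Oxidation of 15 with NaBO3·4H2O in THF/H2O gives methyl (2Z)-5-(furan-3-yl)-2-[(3R)-3-(hydroxymethyl)-4-methylpent-4-en-1-yl]pent-2-enoate F3. I2, PPh3 and imidazole convert it into methyl (2Z)-5-(furan-3-yl)-2-[(3R)-3-(iodomethyl)-4-methylpent-4-en-1-yl]pent-2-enoate F4. Zinc insertion (Zn, LiCl, THF) gives {(2R)-2-[(3Z)-6-(furan-3-yl)-3-(methoxycarbonyl)hex-3-en-1-yl]-3-methylbut-3-en-1-yl}zinc iodide F5. Acid 24 is deprotonated with LiN(SiMe3)2 to lithium (2E,6E)-7-iodo-6-methyl-2-(4-methylpent-3-en-1-yl)hepta-2,6-dienoate F6, and Negishi coupling of F5 with F6 (Pd(OAc)2, SPhos, THF, rt) followed by work-up with dilute HCl gives 25.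

Step 5 (SeO2 oxidation next to a furan; moderate conversion and possible over-oxidation). The fallback sets out from 7 and comes back at 12, and puts the oxygen in before the furan is present. SeO2/t-BuOOH oxidation of 7 gives (2E)-5-bromo-2-methylpent-2-en-1-ol F7, which is silylated (t-BuMe2SiCl, imidazole) to {[(2E)-5-bromo-2-methylpent-2-en-1-yl]oxy}(tert-butyl)dimethylsilane F8. Alkylation of sodiated phosphonoacetate 8 with F8 gives methyl (5E)-2-[bis(2,2,2-trifluoroethoxy)phosphoryl]-7-[(tert-butyldimethylsilyl)oxy]-6-methylhept-5-enoate F9. Deprotonation (KN(SiMe3)2, 18-crown-6) gives potassium (5E)-2-[bis(2,2,2-trifluoroethoxy)phosphoryl]-7-[(tert-butyldimethylsilyl)oxy]-1-methoxy-6-methyl-1-oxohept-5-en-2-ide F10, and olefination with 5 gives methyl (2Z)-2-[(3E)-5-[(tert-butyldimethylsilyl)oxy]-4-methylpent-3-en-1-yl]-5-(furan-3-yl)pent-2-enoate F11. Bu4NF in THF removes the silyl group and gives 12.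

**Further compounds**
F1 | step 7 | methyl (2Z)-5-(furan-3-yl)-2-[(3E)-5-[(methoxycarbonyl)oxy]-4-methylpent-3-en-1-yl]pent-2-enoate | COC(=O)OC/C(C)=C/CC/C(=C/CCc1ccoc1)C(=O)OC
F2 | step 7 | methyl (2Z)-5-(furan-3-yl)-2-[(3R)-4-methyl-3-(4,4,5,5-tetramethyl-1,3,2-dioxaborolan-2-yl)pent-4-en-1-yl]pent-2-enoate | C=C(C)[C@H](B1OC(C)(C)C(C)(C)O1)CC/C(=C/CCc1ccoc1)C(=O)OC
F3 | step 13 | methyl (2Z)-5-(furan-3-yl)-2-[(3R)-3-(hydroxymethyl)-4-methylpent-4-en-1-yl]pent-2-enoate | C=C(C)[C@H](CO)CC/C(=C/CCc1ccoc1)C(=O)OC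
F4 | step 13 | methyl (2Z)-5-(furan-3-yl)-2-[(3R)-3-(iodomethyl)-4-methylpent-4-en-1-yl]pent-2-enoate | C=C(C)[C@H](CI)CC/C(=C/CCc1ccoc1)C(=O)OC
F5 | step 13 | {(2R)-2-[(3Z)-6-(furan-3-yl)-3-(methoxycarbonyl)hex-3-en-1-yl]-3-methylbut-3-en-1-yl}zinc iodide | C=C(C)[C@H](C[Zn]I)CC/C(=C/CCc1ccoc1)C(=O)OC
F6 | step 13 | lithium (2E,6E)-7-iodo-6-methyl-2-(4-methylpent-3-en-1-yl)hepta-2,6-dienoate | [Li+].[O-]C(=O)/C(CCC=C(C)C)=C/CC/C(C)=C/I
F7 | step 5 | (2E)-5-bromo-2-methylpent-2-en-1-ol | OC/C(C)=C/CCBr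
F8 | step 5 | {[(2E)-5-bromo-2-methylpent-2-en-1-yl]oxy}(tert-butyl)dimethylsilane | CC(C)(C)[Si](C)(C)OC/C(C)=C/CCBr
F9 | step 5 | methyl (5E)-2-[bis(2,2,2-trifluoroethoxy)phosphoryl]-7-[(tert-butyldimethylsilyl)oxy]-6-methylhept-5-enoate | COC(=O)C(CC/C=C(\C)CO[Si](C)(C)C(C)(C)C)P(=O)(OCC(F)(F)F)OCC(F)(F)F
F10 | step 5 | potassium (5E)-2-[bis(2,2,2-trifluoroethoxy)phosphoryl]-7-[(tert-butyldimethylsilyl)oxy]-1-methoxy-6-methyl-1-oxohept-5-en-2-ide | [K+].COC(=O)[C-](CC/C=C(\C)CO[Si](C)(C)C(C)(C)C)P(=O)(OCC(F)(F)F)OCC(F)(F)F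
F11 | step 5 | methyl (2Z)-2-[(3E)-5-[(tert-butyldimethylsilyl)oxy]-4-methylpent-3-en-1-yl]-5-(furan-3-yl)pent-2-enoate | CC(C)(C)[Si](C)(C)OC/C(C)=C/CC/C(=C/CCc1ccoc1)C(=O)OC
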